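**Strategy.** The spiro γ-lactone (O–C9–C10H2–C11HMe–C12=O, C9 being the quaternary carbinol carbon of the pyrrolo[1,2-a]azepine) is disconnected at C10–C11. The feature exploited is that this ring is an ester of the tertiary C9 oxygen: an acrylate on that oxygen and a vinyl group on C9 are joined by ring-closing metathesis, which makes C10=C11 and closes the five-membered ring in one operation; reductive methylation then places the C11 methyl anti to the pyrrolidine. The precursor is the acrylate of a vinyl(silylethynyl)carbinol carried by an N-Boc-5-methoxypyrrolidine, made by Felkin-controlled acetylide addition. B-alkyl Suzuki coupling, a vinylogous Mannich reaction and a final N,O-acetalisation complete the tetracycle.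

Key step: step 5

Assumption: the C5 N,O-acetal is taken to equilibrate under the conditions of its formation to the (5S) epimer of the target, and 3-methyltetronic acid is taken as a catalogue compound. Numbering: pyrrolo[1,2-a]azepine C1–C3, N4, C5–C9, C9a; spiro-lactone C10–C12; side-chain lactone C1′–C4′; Boc = tert-butoxycarbonyl, TIPS = triisopropylsilyl.

Step 1
Reactants: 1 methyl (2S)-1-Boc-5-oxopyrrolidine-2-carboxylate
Product: 3 methyl (2S)-1-Boc-5-methoxypyrrolidine-2-carboxylate (C5 epimers), via 5-hydroxy hemiaminal 2 (not isolated)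
Conditions: LiBHEt3, THF, −78 °C; then MeOH, PPTS (cat.), rt
Reagents that add atoms: methanol (CO)
Why: The N-Boc-activated lactam carbonyl is the most electrophilic site for LiBHEt3 at −78 °C and acid-catalysed exchange of the hemiaminal with methanol gives the N,O-acetal (partial imide reduction followed by acetalisation); C2 (the later C9a) is untouched and the new C5 centre is an inconsequential mixture that is erased in step 12.

Step 2
Reactants: 3 methyl (2S)-1-Boc-5-methoxypyrrolidine-2-carboxylate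
Product: 5 tert-butyl (2S)-2-acryloyl-5-methoxypyrrolidine-1-carboxylate, via Weinreb amide 4 (not isolated)
Conditions: MeNH(OMe)·HCl, i-PrMgCl, THF, −20 °C; then CH2=CHMgBr, −20 → 0 °C; inverse quench into cold aq. NaHSO4
Reagents that add atoms: vinylmagnesium bromide (C=C[Mg]Br)
Why: Aminolysis with the chloromagnesium amide gives the Weinreb amide in situ, whose chelated tetrahedral adduct with the vinyl Grignard reagent collapses to the enone only on the cold acidic inverse quench, which also keeps the liberated amine from adding to the enone (Weinreb ketone synthesis).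

Step 3
Reactants: 5 tert-butyl (2S)-2-acryloyl-5-methoxypyrrolidine-1-carboxylate
Product: 6 tert-butyl (2S)-2-[(3R)-3-hydroxy-5-(triisopropylsilyl)pent-1-en-4-yn-3-yl]-5-methoxypyrrolidine-1-carboxylate
Conditions: TIPS–C≡CH, n-BuLi, THF, −78 °C; then 5, −78 °C; AcOH quench at −78 °C
Reagents that add atoms: (triisopropylsilyl)acetylene (C#C[Si](C(C)C)(C(C)C)C(C)C)
Why: The hard lithium acetylide adds 1,2 to the enone under non-chelating Felkin–Anh control (C9a–N bond anti to the nucleophile, approach past C9a–H), the sense known for lithium acetylide additions to cyclic N-Boc α-amino carbonyl compounds, which sets the quaternary C9 centre, and the cold acidic quench keeps the alkoxide from attacking the carbamate.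

Step 4
Reactants: 6 tert-butyl (2S)-2-[(3R)-3-hydroxy-5-(triisopropylsilyl)pent-1-en-4-yn-3-yl]-5-methoxypyrrolidine-1-carboxylate
Product: 7 (3R)-3-[(2S)-1-Boc-5-methoxypyrrolidin-2-yl]-5-(triisopropylsilyl)pent-1-en-4-yn-3-yl prop-2-enoate
Conditions: acryloyl chloride, i-Pr2NEt, DMAP (cat.), CH2Cl2, 0 °C → rt
Reagents that add atoms: acryloyl chloride (C=CC(=O)Cl)
Why: DMAP-catalysed O-acylation of the tertiary but sterically slim propargylic alcohol with the acid chloride proceeds under amine-base conditions without forming the alkoxide that would cyclise onto the Boc group (nucleophilic catalysis of esterification).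

Step 5
Reactants: 7 (3R)-3-[(2S)-1-Boc-5-methoxypyrrolidin-2-yl]-5-(triisopropylsilyl)pent-1-en-4-yn-3-yl prop-2-enoate
Product: 8 tert-butyl (2S)-5-methoxy-2-{(2R)-5-oxo-2-[(triisopropylsilyl)ethynyl]-2,5-dihydrofuran-2-yl}pyrrolidine-1-carboxylate
Conditions: Hoveyda–Grubbs II (5 mol %), toluene (high dilution), 80 °C
Reagents that add atoms: none
Why: The Ru alkylidene loads onto the C9 vinyl group, undergoes [2+2] cycloaddition with the tethered acrylate and cycloreverts with loss of ethylene, which forges C10=C11 and closes the lactone in one turnover. The closest known reaction type is ring-closing olefin metathesis of acrylates of tertiary allylic alcohols to γ,γ-disubstituted butenolides. The single ring closed is the five-membered unsaturated lactone, closed by intramolecular metathesis between the C10 and C11 alkene termini, with the ester O–C9 bond from step 4 as the tether. No stereocentre is created (C11 stays sp2 until step 6) and C9 and C9a are not touched. The step needs cyclisation over cross-metathesis and no enyne metathesis: geminal substitution at C9 favours ring closure, no other ring of reasonable size can form, and the bulky TIPS cap keeps the alkyne out of the catalytic cycle.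

Step 6
Reactants: 8 tert-butyl (2S)-5-methoxy-2-{(2R)-5-oxo-2-[(triisopropylsilyl)ethynyl]-2,5-dihydrofuran-2-yl}pyrrolidine-1-carboxylate
Product: 10 tert-butyl (2S)-5-methoxy-2-{(2R,4R)-4-methyl-5-oxo-2-[(triisopropylsilyl)ethynyl]oxolan-2-yl}pyrrolidine-1-carboxylate, via lithium lactone enolate 9 (not isolated)
Conditions: L-Selectride, THF, −78 °C; then MeI, HMPA, −78 → −30 °C
Reagents that add atoms: iodomethane (CI)
Why: L-Selectride adds hydride 1,4 to the β-unsubstituted butenolide and the lithium enolate so formed is C-methylated on the face anti to the bulky N-Boc-pyrrolidinyl group and syn to the slim alkynyl group at C9 (reductive alkylation of an enoate), which sets C11 as (R).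

Step 7
Reactants: 10 tert-butyl (2S)-5-methoxy-2-{(2R,4R)-4-methyl-5-oxo-2-[(triisopropylsilyl)ethynyl]oxolan-2-yl}pyrrolidine-1-carboxylate
Product: 11 tert-butyl (2S)-2-[(2R,4R)-2-ethynyl-4-methyl-5-oxooxolan-2-yl]-5-methoxypyrrolidine-1-carboxylate
Conditions: TBAF, AcOH, THF, 0 °C → rt
Reagents that add atoms: none
Why: Fluoride cleaves the C(sp)–Si bond and the acetic acid buffer protonates the acetylide at once so that the C11 centre is not epimerised (protodesilylation).

Step 8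
Reactants: 11 tert-butyl (2S)-2-[(2R,4R)-2-ethynyl-4-methyl-5-oxooxolan-2-yl]-5-methoxypyrrolidine-1-carboxylate
Product: 12 tert-butyl (2S)-2-[(2R,4R)-2-ethenyl-4-methyl-5-oxooxolan-2-yl]-5-methoxypyrrolidine-1-carboxylate
Conditions: H2 (1 atm), Lindlar catalyst, quinoline, EtOAc, rt
Reagents that add atoms: none
Why: The lead-poisoned palladium catalyst reduces the terminal alkyne to the alkene and stops there (Lindlar semihydrogenation), leaving lactone, carbamate and N,O-acetal untouched.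

Step 9
Reactants: 13 4-hydroxy-3-methylfuran-2(5H)-one (3-methyltetronic acid)
Product: 14 4-bromo-3-methylfuran-2(5H)-one
Conditions: (COBr)2, DMF (cat.), CH2Cl2, 0 °C → rt
Reagents that add atoms: oxalyl bromide (O=C(Br)C(=O)Br)
Why: The Vilsmeier-type bromoiminium salt formed from oxalyl bromide and DMF activates the enol oxygen of the vinylogous acid and bromide displaces it by addition–elimination (deoxybromination of a tetronic acid).

Step 10
Reactants: 12 tert-butyl (2S)-2-[(2R,4R)-2-ethenyl-4-methyl-5-oxooxolan-2-yl]-5-methoxypyrrolidine-1-carboxylate; 14 4-bromo-3-methylfuran-2(5H)-one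
Product: 16 tert-butyl (2S)-5-methoxy-2-{(2S,4R)-4-methyl-2-[2-(4-methyl-5-oxo-2,5-dihydrofuran-3-yl)ethyl]-5-oxooxolan-2-yl}pyrrolidine-1-carboxylate, via B-alkyl-9-BBN adduct 15 (not isolated)
Conditions: 9-BBN, THF, rt; then 14, Pd(dppf)Cl2 (5 mol %), AsPh3, K3PO4, DMF–H2O, rt
Reagents that add atoms: none
Why: 9-BBN places boron on the terminal carbon C7 of the neopentyl-type vinyl group for steric reasons and the B-alkyl Suzuki–Miyaura coupling then joins C7 to C6 of the vinylogous acyl bromide under mild base that the lactone and N,O-acetal tolerate; no stereocentre is formed.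

Step 11
Reactants: 17 3-methylfuran-2(5H)-one
Product: 18 triisopropyl[(3-methylfuran-2-yl)oxy]silane
Conditions: TIPSOTf, Et3N, CH2Cl2, 0 °C
Reagents that add atoms: triisopropylsilyl trifluoromethanesulfonate (CC(C)[Si](OS(=O)(=O)C(F)(F)F)(C(C)C)C(C)C)
Why: Soft enolisation of the butenolide with the silyl triflate and triethylamine gives the aromatic 2-silyloxyfuran (silyl dienol ether formation).

Step 12
Reactants: 16 tert-butyl (2S)-5-methoxy-2-{(2S,4R)-4-methyl-2-[2-(4-methyl-5-oxo-2,5-dihydrofuran-3-yl)ethyl]-5-oxooxolan-2-yl}pyrrolidine-1-carboxylate; 18 triisopropyl[(3-methylfuran-2-yl)oxy]silane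
Product: 19 tert-butyl (2S,5S)-2-{(2S,4R)-4-methyl-2-[2-(4-methyl-5-oxo-2,5-dihydrofuran-3-yl)ethyl]-5-oxooxolan-2-yl}-5-[(2S)-4-methyl-5-oxo-2,5-dihydrofuran-2-yl]pyrrolidine-1-carboxylate
Conditions: TIPSOTf (10 mol %), CH2Cl2, −78 → 0 °C
Reagents that add atoms: none
Why: Catalytic silyl triflate ionises the N,O-acetal to the N-Boc iminium ion, which the silyloxyfuran attacks through its C5 (vinylogous Mannich reaction) anti to the bulky quaternary substituent at C9a, setting C3 trans to C9a, and with the threo preference typical of 2-silyloxyfurans, setting C1′.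

Step 13
Reactants: 19 tert-butyl (2S,5S)-2-{(2S,4R)-4-methyl-2-[2-(4-methyl-5-oxo-2,5-dihydrofuran-3-yl)ethyl]-5-oxooxolan-2-yl}-5-[(2S)-4-methyl-5-oxo-2,5-dihydrofuran-2-yl]pyrrolidine-1-carboxylate
Product: 20 tert-butyl (2S,5S)-2-{(2S,4R)-4-methyl-2-[2-(4-methyl-5-oxo-2,5-dihydrofuran-3-yl)ethyl]-5-oxooxolan-2-yl}-5-[(2S,4S)-4-methyl-5-oxooxolan-2-yl]pyrrolidine-1-carboxylate
Conditions: H2 (1 atm), 5% Rh/C, EtOAc, rt
Reagents that add atoms: none
Why: Hydrogen is delivered to the trisubstituted butenolide from the face opposite the pyrrolidine at C1′ to give the cis-α,γ-disubstituted lactone (heterogeneous hydrogenation; sets C3′), while the tetrasubstituted butenolide is too hindered to react and rhodium limits allylic C–O hydrogenolysis.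

Step 14
Reactants: 20 tert-butyl (2S,5S)-2-{(2S,4R)-4-methyl-2-[2-(4-methyl-5-oxo-2,5-dihydrofuran-3-yl)ethyl]-5-oxooxolan-2-yl}-5-[(2S,4S)-4-methyl-5-oxooxolan-2-yl]pyrrolidine-1-carboxylate
Product: 22 tert-butyl (2S,5S)-2-{(2S,4R)-2-[2-(2-hydroxy-4-methyl-5-oxo-2,5-dihydrofuran-3-yl)ethyl]-4-methyl-5-oxooxolan-2-yl}-5-[(2S,4S)-4-methyl-5-oxooxolan-2-yl]pyrrolidine-1-carboxylate (lactol epimers), via 2-silyloxyfuran 21 (not isolated)
Conditions: TIPSOTf, Et3N, CH2Cl2, 0 °C; then DMDO, acetone, −78 °C; aq. citric acid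
Reagents that add atoms: dimethyldioxirane (CC1(C)OO1)
Why: The butenolide, far more acidic at C5 than the two saturated lactones, is silylated to the aromatic 2-silyloxyfuran, which dimethyldioxirane oxidises at C5 to the γ-hydroxybutenolide (oxidation of a 2-silyloxyfuran); the lactol is a mixture of epimers that converge in step 15.

Step 15
Reactants: 22 tert-butyl (2S,5S)-2-{(2S,4R)-2-[2-(2-hydroxy-4-methyl-5-oxo-2,5-dihydrofuran-3-yl)ethyl]-4-methyl-5-oxooxolan-2-yl}-5-[(2S,4S)-4-methyl-5-oxooxolan-2-yl]pyrrolidine-1-carboxylate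
Product: 24 target CNP0155196.1 (3S,5S,9S,9aS,11R,1′S,3′S), via pyrrolidinium trifluoroacetate 23 (not isolated)
Conditions: TFA, CH2Cl2, 0 °C; evaporate; then NaHCO3, 4 Å MS, MeCN (high dilution), rt → 40 °C
Reagents that add atoms: none
Why: Acidolysis removes the Boc group and the freed pyrrolidine nitrogen condenses with the lactol, a masked aldehyde, to the cyclic N,O-acetal, closing the azepine ring (intramolecular aminal formation, 7-exo-trig on the ring-opened iminium ion followed by relactonisation); C5 is set under thermodynamic control because the acetal re-opens reversibly.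

**Compound list**

1 | methyl (2S)-1-Boc-5-oxopyrrolidine-2-carboxylate (Boc-L-pyroglutamic acid methyl ester) | COC(=O)[C@@H]1CCC(=O)N1C(=O)OC(C)(C)C | starting material
2 | methyl (2S)-1-Boc-5-hydroxypyrrolidine-2-carboxylate (C5 epimers) | COC(=O)[C@@H]1CCC(O)N1C(=O)OC(C)(C)C | intermediate
3 | methyl (2S)-1-Boc-5-methoxypyrrolidine-2-carboxylate (C5 epimers) | COC(=O)[C@@H]1CCC(OC)N1C(=O)OC(C)(C)C | intermediate
4 | tert-butyl (2S)-5-methoxy-2-[methoxy(methyl)carbamoyl]pyrrolidine-1-carboxylate | CON(C)C(=O)[C@@H]1CCC(OC)N1C(=O)OC(C)(C)C | intermediate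
5 | tert-butyl (2S)-2-acryloyl-5-methoxypyrrolidine-1-carboxylate | C=CC(=O)[C@@H]1CCC(OC)N1C(=O)OC(C)(C)C | intermediate
6 | tert-butyl (2S)-2-[(3R)-3-hydroxy-5-(triisopropylsilyl)pent-1-en-4-yn-3-yl]-5-methoxypyrrolidine-1-carboxylate | CC(C)[Si](C(C)C)(C(C)C)C#C[C@](O)(C=C)[C@@H]1CCC(OC)N1C(=O)OC(C)(C)C | intermediate
7 | (3R)-3-[(2S)-1-Boc-5-methoxypyrrolidin-2-yl]-5-(triisopropylsilyl)pent-1-en-4-yn-3-yl prop-2-enoate | CC(C)[Si](C(C)C)(C(C)C)C#C[C@](OC(=O)C=C)(C=C)[C@@H]1CCC(OC)N1C(=O)OC(C)(C)C | intermediate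
8 | tert-butyl (2S)-5-methoxy-2-{(2R)-5-oxo-2-[(triisopropylsilyl)ethynyl]-2,5-dihydrofuran-2-yl}pyrrolidine-1-carboxylate | CC(C)[Si](C(C)C)(C(C)C)C#C[C@]1(C=CC(=O)O1)[C@@H]2CCC(OC)N2C(=O)OC(C)(C)C | intermediate
9 | lithium (5R)-5-[(2S)-1-Boc-5-methoxypyrrolidin-2-yl]-5-[(triisopropylsilyl)ethynyl]-4,5-dihydrofuran-2-olate | CC(C)[Si](C(C)C)(C(C)C)C#C[C@]1(CC=C([O-])O1)[C@@H]2CCC(OC)N2C(=O)OC(C)(C)C.[Li+] | intermediate
10 | tert-butyl (2S)-5-methoxy-2-{(2R,4R)-4-methyl-5-oxo-2-[(triisopropylsilyl)ethynyl]oxolan-2-yl}pyrrolidine-1-carboxylate | CC(C)[Si](C(C)C)(C(C)C)C#C[C@]1(C[C@@H](C)C(=O)O1)[C@@H]2CCC(OC)N2C(=O)OC(C)(C)C | intermediate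
11 | tert-butyl (2S)-2-[(2R,4R)-2-ethynyl-4-methyl-5-oxooxolan-2-yl]-5-methoxypyrrolidine-1-carboxylate | C#C[C@]1(C[C@@H](C)C(=O)O1)[C@@H]2CCC(OC)N2C(=O)OC(C)(C)C | intermediate
12 | tert-butyl (2S)-2-[(2R,4R)-2-ethenyl-4-methyl-5-oxooxolan-2-yl]-5-methoxypyrrolidine-1-carboxylate | C=C[C@]1(C[C@@H](C)C(=O)O1)[C@@H]2CCC(OC)N2C(=O)OC(C)(C)C | intermediate
13 | 4-hydroxy-3-methylfuran-2(5H)-one (3-methyltetronic acid) | CC1=C(O)COC1=O | starting material
14 | 4-bromo-3-methylfuran-2(5H)-one | CC1=C(Br)COC1=O | intermediate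
15 | tert-butyl (2S)-2-{(2S,4R)-2-[2-(9-borabicyclo[3.3.1]nonan-9-yl)ethyl]-4-methyl-5-oxooxolan-2-yl}-5-methoxypyrrolidine-1-carboxylate | B1(C2CCCC1CCC2)CC[C@]3(C[C@@H](C)C(=O)O3)[C@@H]4CCC(OC)N4C(=O)OC(C)(C)C | intermediate
16 | tert-butyl (2S)-5-methoxy-2-{(2S,4R)-4-methyl-2-[2-(4-methyl-5-oxo-2,5-dihydrofuran-3-yl)ethyl]-5-oxooxolan-2-yl}pyrrolidine-1-carboxylate | CC1=C(COC1=O)CC[C@]2(C[C@@H](C)C(=O)O2)[C@@H]3CCC(OC)N3C(=O)OC(C)(C)C | intermediate
17 | 3-methylfuran-2(5H)-one | CC1=CCOC1=O | starting material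
18 | triisopropyl[(3-methylfuran-2-yl)oxy]silane | Cc1ccoc1O[Si](C(C)C)(C(C)C)C(C)C | intermediate
19 | tert-butyl (2S,5S)-2-{(2S,4R)-4-methyl-2-[2-(4-methyl-5-oxo-2,5-dihydrofuran-3-yl)ethyl]-5-oxooxolan-2-yl}-5-[(2S)-4-methyl-5-oxo-2,5-dihydrofuran-2-yl]pyrrolidine-1-carboxylate | CC1=C(COC1=O)CC[C@]2(C[C@@H](C)C(=O)O2)[C@@H]3CC[C@@H]([C@@H]4C=C(C)C(=O)O4)N3C(=O)OC(C)(C)C | intermediate
20 | tert-butyl (2S,5S)-2-{(2S,4R)-4-methyl-2-[2-(4-methyl-5-oxo-2,5-dihydrofuran-3-yl)ethyl]-5-oxooxolan-2-yl}-5-[(2S,4S)-4-methyl-5-oxooxolan-2-yl]pyrrolidine-1-carboxylate | CC1=C(COC1=O)CC[C@]2(C[C@@H](C)C(=O)O2)[C@@H]3CC[C@@H]([C@@H]4C[C@H](C)C(=O)O4)N3C(=O)OC(C)(C)C | intermediate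
21 | tert-butyl (2S,5S)-2-{(2S,4R)-4-methyl-2-[2-(4-methyl-5-(triisopropylsilyloxy)furan-3-yl)ethyl]-5-oxooxolan-2-yl}-5-[(2S,4S)-4-methyl-5-oxooxolan-2-yl]pyrrolidine-1-carboxylate | CC(C)[Si](Oc1occ(CC[C@]2(C[C@@H](C)C(=O)O2)[C@@H]3CC[C@@H]([C@@H]4C[C@H](C)C(=O)O4)N3C(=O)OC(C)(C)C)c1C)(C(C)C)C(C)C | intermediate
22 | tert-butyl (2S,5S)-2-{(2S,4R)-2-[2-(2-hydroxy-4-methyl-5-oxo-2,5-dihydrofuran-3-yl)ethyl]-4-methyl-5-oxooxolan-2-yl}-5-[(2S,4S)-4-methyl-5-oxooxolan-2-yl]pyrrolidine-1-carboxylate (lactol epimers) | CC1=C(C(O)OC1=O)CC[C@]2(C[C@@H](C)C(=O)O2)[C@@H]3CC[C@@H]([C@@H]4C[C@H](C)C(=O)O4)N3C(=O)OC(C)(C)C | intermediate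
23 | (2S,5S)-2-{(2S,4R)-2-[2-(2-hydroxy-4-methyl-5-oxo-2,5-dihydrofuran-3-yl)ethyl]-4-methyl-5-oxooxolan-2-yl}-5-[(2S,4S)-4-methyl-5-oxooxolan-2-yl]pyrrolidinium trifluoroacetate | CC1=C(C(O)OC1=O)CC[C@]2(C[C@@H](C)C(=O)O2)[C@@H]3CC[C@@H]([C@@H]4C[C@H](C)C(=O)O4)N3.OC(=O)C(F)(F)F | intermediate
24 | CNP0155196.1: pyrrolo[1,2-a]azepine fused at C5–C6 to a 3-methylbutenolide through the C5 N,O-acetal, spiro-fused at C9 to an α-methyl-γ-butyrolactone, C3 carrying a cis-α-methyl-γ-butyrolactone; (3S,5S,9S,9aS,11R,1′S,3′S) | CC1=C2CC[C@]3(C[C@@H](C)C(=O)O3)[C@@H]3CC[C@@H]([C@@H]4C[C@H](C)C(=O)O4)N3[C@H]2OC1=O | target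

**Step count and risks**

Total step count: 15. Longest linear sequence: 13 steps (steps 1–8, 10, 12–15).

Step 6 is the first likely point of failure. The hindered hydride may add 1,2 to the lactone carbonyl, and the borane-associated enolate may be methylated slowly, so that proton transfer erodes conversion and facial selectivity. The fallback sets out from 8 and comes back at 10. Conjugate reduction with catalytic copper hydride ([(Ph3P)CuH]6, PhSiH3, toluene, rt) should give the saturated lactone tert-butyl (2S)-5-methoxy-2-{(2R)-5-oxo-2-[(triisopropylsilyl)ethynyl]oxolan-2-yl}pyrrolidine-1-carboxylate F1. Its free lithium enolate (LiHMDS, THF, −78 °C) would then be methylated with iodomethane anti to the pyrrolidinyl group to give 10.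

Step 12 is the second. Facial selectivity at the N-Boc iminium ion may be poor, because allylic strain to the carbamate can tilt the C9a substituent and open the cis face, and the threo preference may be weak. The fallback sets out from 16 and comes back at 19. TFA in CH2Cl2 should remove the Boc group and methanol to give, after neutralisation, the cyclic imine (3R,5S)-5-[(2S)-3,4-dihydro-2H-pyrrol-2-yl]-3-methyl-5-[2-(4-methyl-5-oxo-2,5-dihydrofuran-3-yl)ethyl]oxolan-2-one F2. Without the carbamate, the C9a substituent sits pseudo-equatorial, and Mannich addition of 18 (BF3·OEt2, CH2Cl2, −78 °C) should occur anti to it to give the secondary amine (3R,5S)-3-methyl-5-[2-(4-methyl-5-oxo-2,5-dihydrofuran-3-yl)ethyl]-5-{(2S,5S)-5-[(2S)-4-methyl-5-oxo-2,5-dihydrofuran-2-yl]pyrrolidin-2-yl}oxolan-2-one F3. Reprotection with Boc2O and Et3N gives 19.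

Step 15 is the third. The seven-membered ring may close slowly, so that O→N acyl transfer from the neighbouring lactones to the free amine, or oligomerisation, takes over. The fallback sets out from 20 and comes back at 24, bypassing step 14. Wohl–Ziegler bromination (NBS, AIBN, PhCF3, 80 °C) at the doubly activated C5 methylene should give tert-butyl (2S,5S)-2-{(2S,4R)-2-[2-(2-bromo-4-methyl-5-oxo-2,5-dihydrofuran-3-yl)ethyl]-4-methyl-5-oxooxolan-2-yl}-5-[(2S,4S)-4-methyl-5-oxooxolan-2-yl]pyrrolidine-1-carboxylate F4. TFA then removes the Boc group to give (2S,5S)-2-{(2S,4R)-2-[2-(2-bromo-4-methyl-5-oxo-2,5-dihydrofuran-3-yl)ethyl]-4-methyl-5-oxooxolan-2-yl}-5-[(2S,4S)-4-methyl-5-oxooxolan-2-yl]pyrrolidinium trifluoroacetate F5, which is not isolated. i-Pr2NEt in dilute MeCN should trigger intramolecular N-alkylation through the acyloxy-stabilised allyl cation to give 24.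

**Further compounds**

F1 | step 6 | tert-butyl (2S)-5-methoxy-2-{(2R)-5-oxo-2-[(triisopropylsilyl)ethynyl]oxolan-2-yl}pyrrolidine-1-carboxylate | CC(C)[Si](C(C)C)(C(C)C)C#C[C@]1(CCC(=O)O1)[C@@H]2CCC(OC)N2C(=O)OC(C)(C)C
F2 | step 12 | (3R,5S)-5-[(2S)-3,4-dihydro-2H-pyrrol-2-yl]-3-methyl-5-[2-(4-methyl-5-oxo-2,5-dihydrofuran-3-yl)ethyl]oxolan-2-one | CC1=C(COC1=O)CC[C@]2(C[C@@H](C)C(=O)O2)[C@@H]3CCC=N3
F3 | step 12 | (3R,5S)-3-methyl-5-[2-(4-methyl-5-oxo-2,5-dihydrofuran-3-yl)ethyl]-5-{(2S,5S)-5-[(2S)-4-methyl-5-oxo-2,5-dihydrofuran-2-yl]pyrrolidin-2-yl}oxolan-2-one | CC1=C(COC1=O)CC[C@]2(C[C@@H](C)C(=O)O2)[C@@H]3CC[C@@H]([C@@H]4C=C(C)C(=O)O4)N3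
F4 | step 15 | tert-butyl (2S,5S)-2-{(2S,4R)-2-[2-(2-bromo-4-methyl-5-oxo-2,5-dihydrofuran-3-yl)ethyl]-4-methyl-5-oxooxolan-2-yl}-5-[(2S,4S)-4-methyl-5-oxooxolan-2-yl]pyrrolidine-1-carboxylate | CC1=C(C(Br)OC1=O)CC[C@]2(C[C@@H](C)C(=O)O2)[C@@H]3CC[C@@H]([C@@H]4C[C@H](C)C(=O)O4)N3C(=O)OC(C)(C)C
F5 | step 15 | (2S,5S)-2-{(2S,4R)-2-[2-(2-bromo-4-methyl-5-oxo-2,5-dihydrofuran-3-yl)ethyl]-4-methyl-5-oxooxolan-2-yl}-5-[(2S,4S)-4-methyl-5-oxooxolan-2-yl]pyrrolidinium trifluoroacetate | CC1=C(C(Br)OC1=O)CC[C@]2(C[C@@H](C)C(=O)O2)[C@@H]3CC[C@@H]([C@@H]4C[C@H](C)C(=O)O4)N3.OC(=O)C(F)(F)F
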